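**Retrosynthetic overview**

1. Numbering used throughout: C1(=O)–C2=C3(Me)–C4–C5–C6(Me2)–C7(OAng)–C8(OiBu)–C9H2–C10(Me)–C11, with cyclobutane C4–C10–C11–C5, enone ring C1–C2–C3–C4–C10–C11 (together a bicyclo[3.1.1]heptenone) and seven-membered ring C4–C5–C6–C7–C8–C9–C10. Endgame: the two esters go onto the 7,8-diol last, C11–H comes from a bridgehead C11–CO2H (traceless activating group), and C2=C3 comes from β-elimination at C3.
2. Key disconnection: C3–C4 and C10–C11 together, from monocyclic cycloheptene 19 (C4=C10 alkene; C5 side chain C11H(CO2Me)–C1(=O)–C2H2–C3(dioxolane)–CH3) by a ketal-initiated, enol-silane-terminated cation–olefin bicyclization that closes the six- and the four-membered ring in one operation.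
3. Enabling feature: C1 and C3 of the enone ring are a masked 1,3-dicarbonyl whose two arms end on the adjacent seven-ring carbons C4 and C10. C10 is the methyl-bearing alkene carbon, so an electrophile at C3 leaves a tertiary cation on C10; C11, the enolisable carbon of C1, sits 1,3 to C4 through C5 and can close onto C10 (a terpinyl-to-pinyl relationship).
4. Cycloheptene 19: C5–C11 by Johnson–Claisen transfer from a C10 tertiary allylic alcohol; that alcohol by O8-directed epoxidation and selenoxide transposition; O7 by O8-directed reduction; O8 by asymmetric enol-ether oxidation of karahanaenone, which comes from linalool by Claisen ring expansion.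
5. Ring order: seven-membered ring first (step 2), then enone ring and cyclobutane together (step 13).

Key step: step 13

Assumption (step 1): bromoetherification of linalool is taken to give the 5-exo tetrahydrofuran; any tetrahydropyran regioisomer would be separated.
Assumption (step 4): the L-fructose-derived ketone catalyst is expected, from the spiro transition-state model by analogy with 1-substituted cycloalkenes, to give the (S)-alcohol; the sense must be confirmed and the other catalyst enantiomer used if it is reversed.

**Route**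

Step 1
Reactants: 1 (±)-linalool
Product: 2 2-(2-bromopropan-2-yl)-5-methyl-5-vinyltetrahydrofuran (racemic, both diastereomers)
Conditions: NBS, CH2Cl2, 0 °C
Reagents that add atoms: N-bromosuccinimide, O=C1CCC(=O)N1Br
Why: Bromoetherification: bromonium formation on the trisubstituted alkene and 5-exo capture by the tertiary hydroxyl should give the tetrahydrofuran with bromine on the tertiary carbon; both stereocentres are erased in step 2.

Step 2
Reactants: 2
Product: 4 karahanaenone (2,2,5-trimethylcyclohept-4-en-1-one), via isopropylidene enol ether 3 (not isolated)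
Conditions: 2,4,6-collidine, 170 °C (sealed tube)
Reagents that add atoms: none
Why: E2 loss of HBr toward the ring C–H should give the allyl vinyl ether 3, which undergoes a Claisen rearrangement with ring expansion to the achiral 4-cycloheptenone, forming C5–C6 and the C4=C10(Me) alkene.

Step 3
Reactants: 4
Product: 5 triethylsilyl enol ether of 4 (triethyl[(4,7,7-trimethylcyclohepta-1,4-dien-1-yl)oxy]silane)
Conditions: Et3SiOTf, Et3N, CH2Cl2, 0 °C
Reagents that add atoms: triethylsilyl triflate, CC[Si](CC)(CC)OS(=O)(=O)C(F)(F)F
Why: Soft enolisation (silyl triflate and amine) can only go toward C8 because C6 is quaternary, so a single enol ether should form.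

Step 4
Reactants: 5
Product: 7 (S)-7-hydroxy-2,2,5-trimethylcyclohept-4-en-1-one, via silyloxy epoxide 6 (not isolated)
Conditions: ent-Shi ketone (1,2:4,5-di-O-isopropylidene-β-L-erythro-2,3-hexodiulo-2,6-pyranose, 0.3 equiv), KHSO5 (Oxone), K2CO3, MeCN/dimethoxymethane/aq. Na2B4O7 buffer, 0 °C; then AcOH, THF/H2O
Reagents that add atoms: potassium peroxymonosulfate (KHSO5), [K+].[O-]S(=O)(=O)OO
Why: Shi asymmetric epoxidation (chiral dioxirane) of the electron-rich enol ether, which should react faster than the remote trisubstituted alkene, followed by hydrolysis of the silyloxy epoxide (Rubottom-type α-hydroxylation) sets C8 under catalyst control.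

Step 5
Reactants: 7
Product: 8 epoxy hydroxy ketone (C4–C10 epoxide, oxygen cis to the C8 hydroxyl)
Conditions: VO(acac)2 (cat.), t-BuOOH, CH2Cl2, 0 °C to rt
Reagents that add atoms: tert-butyl hydroperoxide, CC(C)(C)OO
Why: Hydroxyl-directed vanadium-catalysed epoxidation of the homoallylic alcohol should deliver oxygen to the alkene face cis to the C8 hydroxyl, setting C10 and C4.

Step 6
Reactants: 8
Product: 9 epoxy trans-7,8-diol (O7 trans to O8; epoxide oxygen cis to O8)
Conditions: Me4NBH(OAc)3, MeCN/AcOH, −30 °C
Reagents that add atoms: none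
Why: Hydroxyl-directed triacetoxyborohydride reduction (Saksena–Evans type) delivers hydride from boron bound to O8, so the new C7 hydroxyl should be trans to the C8 hydroxyl.

Step 7
Reactants: 9
Product: 10 7,8-bis(tert-butyldimethylsilyl) ether of 9
Conditions: TBSOTf, 2,6-lutidine, CH2Cl2, −78 to 0 °C
Reagents that add atoms: tert-butyldimethylsilyl triflate, CC(C)(C)[Si](C)(C)OS(=O)(=O)C(F)(F)F
Why: Silyl ether protection with the silyl triflate and a hindered base, needed for the neopentyl C7 hydroxyl, should leave the epoxide untouched at low temperature.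

Step 8
Reactants: 10
Product: 13 tertiary allylic alcohol (C10–OH cis to O8; C4=C5 alkene; 7,8-bis-OTBS), via hydroxy selenide 11 (not isolated), via selenoxide 12 (not isolated)
Conditions: (PhSe)2, NaBH4, EtOH, 80 °C; then 30% H2O2, pyridine, THF, 0 °C to rt
Reagents that add atoms: none
Why: Sharpless-type epoxide-to-allylic-alcohol transposition: selenolate opens the epoxide by SN2 at the less substituted C4, and selenoxide syn-elimination can only go toward C5, so the C10–O bond and its configuration are kept.

Step 9
Reactants: 13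
Product: 15 methyl ester (C5–CH2CO2Me cis to O8; C4=C10(Me) alkene; 7,8-bis-OTBS), via ketene acetal 14 (not isolated)
Conditions: MeC(OMe)3, EtCO2H (cat.), xylenes, 140 °C, MeOH distilled off
Reagents that add atoms: trimethyl orthoacetate, CC(OC)(OC)OC
Why: Johnson–Claisen rearrangement through ketene acetal 14 is suprafacial, so the new C5–C11 bond should form on the ring face that carried the C10 oxygen (cis to O8) while the C4=C10(Me) alkene is regenerated.

Step 10
Reactants: 16 fructone (ethyl 2-(2-methyl-1,3-dioxolan-2-yl)acetate)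
Product: 17 2-(2-methyl-1,3-dioxolan-2-yl)acetaldehyde
Conditions: i-Bu2AlH, CH2Cl2, −78 °C; aqueous work-up
Reagents that add atoms: none
Why: Partial ester reduction with i-Bu2AlH at low temperature stops at the aluminium hemiacetal, which gives the aldehyde on work-up.

Step 11
Reactants: 15 methyl ester; 17 aldehyde
Product: 18 β-hydroxy ester (mixture at C11 and C1)
Conditions: LiN(i-Pr)2, THF, −78 °C; then 17; AcOH quench
Reagents that add atoms: none
Why: Aldol addition of the lithium ester enolate to the aldehyde; the new centres at C11 and C1 are not controlled because both are erased later.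

Step 12
Reactants: 18
Product: 19 β-keto ester (C5 side chain CH(CO2Me)–C(=O)–CH2–C(dioxolane)–CH3; C11 epimers)
Conditions: Dess–Martin periodinane, NaHCO3, CH2Cl2, rt
Reagents that add atoms: none
Why: Dess–Martin oxidation of the secondary alcohol under buffered conditions should leave ketal, silyl ethers and alkene intact.

Step 13
Reactants: 19
Product: 21 tricyclic β-keto ester (C11–CO2Me; C3 bearing CH3 and OCH2CH2OTBS as a C3 mixture; 7,8-bis-OTBS), via silyl enol ether 20 (not isolated)
Conditions: Et3N (1.05 equiv), TBSOTf (1.05 equiv), CH2Cl2, −78 °C; then TBSOTf (0.3 equiv), 2,6-di-tert-butyl-4-methylpyridine (0.1 equiv), −78 to −40 °C, high dilution; aq. NaHCO3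
Reagents that add atoms: tert-butyldimethylsilyl triflate, CC(C)(C)[Si](C)(C)OS(=O)(=O)C(F)(F)F
Why: Proposed new method: TBSOTf/Et3N first turns the β-keto ester into its O-silyl enol ether 20 (C11=C1), then catalytic TBSOTf opens the dioxolane at C3 to a 2-silyloxyethyl oxocarbenium ion, which the C4=C10 alkene attacks through C4 (Prins closure), leaving a tertiary, terpinyl-type cation on methyl-bearing C10 that is captured by the enol-silane carbon C11 with return of TBSOTf; the closest known reactions are acetal-initiated Prins (Mukaiyama-type) cation–olefin cyclizations terminated by enol silanes or β-keto esters, the closure of a tertiary cation onto an enol ether in Gassman-type cationic [2+2] cycloadditions, and the terpinyl-to-pinyl step of pinene cyclases. The six-membered ring C3–C2–C1–C11–C5–C4 closes 6-exo-trig with respect to the alkene (bond C3–C4, C10 outside the ring), and the four-membered ring C4–C10–C11–C5 closes by attack of C11 on the C10 cation with the enol double bond exo to the new ring (bond C10–C11), completing the bicyclo[3.1.1]heptanone. C4, C10 and C11 are dictated by C5: the chain hangs from one face of the seven-membered ring, both bonds must form on that face, and the tricycle allows only one relative configuration of its four cyclobutane carbons, while C3 forms as a mixture and is erased in step 14. The ester on C11 fixes the enolisation site and, through silyl exchange between the two carbonyl oxygens, lets the enol geometry equilibrate to the one with C5 cis to C2 that a six-membered ring through C11=C1 demands; it is removed in steps 15 and 16. The step needs alkene attack on the oxocarbenium ion to outrun direct four-ring aldol closure by the enol silane, and capture of the C10 cation to outrun proton loss or trapping by the C7 silyl-ether oxygen; the modest nucleophilicity of the ester-conjugated enol silane, base-free low-temperature conditions and the 1,3-placement of C11 and C4 in the new ring are relied on for this.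

Step 14
Reactants: 21
Product: 22 tricyclic enone ester (C1(=O)–C2=C3(Me); C11–CO2Me; 7,8-bis-OTBS)
Conditions: DBU, toluene, 80 °C
Reagents that add atoms: none
Why: E1cB elimination of the β-alkoxy group through the C2 enolate should give the conjugated enone, elimination toward bridgehead C4 being excluded by Bredt's rule.

Step 15
Reactants: 22
Product: 23 bridgehead β-keto acid (C11–CO2H)
Conditions: LiI, pyridine, 115 °C; then aq. HCl
Reagents that add atoms: none
Why: SN2 demethylation of the hindered methyl ester by iodide gives the β-keto acid, which should not decarboxylate thermally because the required enol would be a bridgehead alkene.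

Step 16
Reactants: 23
Product: 24 7,8-bis-OTBS longipin-2-en-1-one (C11–H)
Conditions: 9-mesityl-10-phenylacridinium tetrafluoroborate (cat.), (PhS)2 (cat.), 2,6-lutidine (cat.), CF3CH2OH, 450 nm LEDs, rt
Reagents that add atoms: none
Why: Photoredox hydrodecarboxylation: oxidation of the carboxylate, loss of CO2 and hydrogen-atom transfer from thiophenol to the bridgehead radical, whose configuration is fixed by the cage.

Step 17
Reactants: 24
Product: 25 7,8-diol (longipin-2-en-1-one with O7 trans to O8)
Conditions: HF·pyridine, THF, 0 °C to rt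
Reagents that add atoms: none
Why: Fluoride-mediated cleavage of both silyl ethers.

Step 18
Reactants: 25
Product: 26 8-isobutyrate (7-OH free)
Conditions: (i-PrCO)2O (1.05 equiv), Et3N, DMAP (cat.), CH2Cl2, −20 °C
Reagents that add atoms: isobutyric anhydride, CC(C)C(=O)OC(=O)C(C)C
Why: DMAP-catalysed acylation should go to the less hindered C8 hydroxyl, the C7 hydroxyl being neopentyl (next to C6).

Step 19
Reactants: 26
Product: 27 target (7-angelate, 8-isobutyrate)
Conditions: angelic acid, 2,4,6-trichlorobenzoyl chloride, Et3N, toluene, rt; then 26, 80 °C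
Reagents that add atoms: angelic acid, C/C=C(/C)C(=O)O
Why: Yamaguchi esterification through the mixed anhydride should acylate the hindered C7 hydroxyl without Z-to-E isomerisation of the angelate.

**Compound list**

1 | (±)-linalool | C=CC(C)(O)CCC=C(C)C | starting material
2 | 2-(2-bromopropan-2-yl)-5-methyl-5-vinyltetrahydrofuran (racemic, both diastereomers) | C=CC1(C)CCC(O1)C(C)(C)Br | intermediate
3 | 2-methyl-5-(propan-2-ylidene)-2-vinyltetrahydrofuran (racemic) | C=CC1(C)CCC(=C(C)C)O1 | intermediate
4 | karahanaenone, 2,2,5-trimethylcyclohept-4-en-1-one | O=C1CCC(C)=CCC1(C)C | intermediate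
5 | triethyl[(4,7,7-trimethylcyclohepta-1,4-dien-1-yl)oxy]silane | CC[Si](CC)(CC)OC1=CCC(C)=CCC1(C)C | intermediate
6 | silyloxy epoxide of 5 (epoxide on the enol ether, oxygen on the face that becomes the (S)-hydroxyl) | CC[Si](CC)(CC)O[C@]12O[C@H]1CC(C)=CCC2(C)C | intermediate
7 | (S)-7-hydroxy-2,2,5-trimethylcyclohept-4-en-1-one (hydroxyl on C8 of the target numbering) | O=C1[C@@H](O)CC(C)=CCC1(C)C | intermediate
8 | epoxy hydroxy ketone: 7 with the C4–C10 epoxide cis to the C8 hydroxyl | O=C1[C@@H](O)C[C@@]2(C)O[C@H]2CC1(C)C | intermediate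
9 | epoxy diol: C7–OH trans to C8–OH, epoxide oxygen cis to C8–OH | O[C@@H]1[C@@H](O)C[C@@]2(C)O[C@H]2CC1(C)C | intermediate
10 | 7,8-bis-TBS ether of 9 | CC(C)(C)[Si](C)(C)O[C@@H]1[C@@H](O[Si](C)(C)C(C)(C)C)C[C@@]2(C)O[C@H]2CC1(C)C | intermediate
11 | hydroxy selenide: C10–OH (cis to O8), C4–SePh trans to it, 7,8-bis-OTBS | CC(C)(C)[Si](C)(C)O[C@@H]1[C@@H](O[Si](C)(C)C(C)(C)C)C[C@@](C)(O)[C@H]([Se]c2ccccc2)CC1(C)C | intermediate
12 | selenoxide of 11 | CC(C)(C)[Si](C)(C)O[C@@H]1[C@@H](O[Si](C)(C)C(C)(C)C)C[C@@](C)(O)[C@H]([Se](=O)c2ccccc2)CC1(C)C | intermediate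
13 | tertiary allylic alcohol: C10(OH)(CH3) with OH cis to O8, C4=C5 alkene, 7,8-trans-bis-OTBS | CC(C)(C)[Si](C)(C)O[C@@H]1[C@@H](O[Si](C)(C)C(C)(C)C)C[C@@](C)(O)C=CC1(C)C | intermediate
14 | mixed ketene acetal of 13 (C10–O–C(OMe)=CH2) | CC(C)(C)[Si](C)(C)O[C@@H]1[C@@H](O[Si](C)(C)C(C)(C)C)C[C@@](C)(OC(=C)OC)C=CC1(C)C | intermediate
15 | methyl ester: C5–CH2CO2Me cis to O8 and trans to O7, C4=C10(CH3) alkene, 7,8-bis-OTBS | CC(C)(C)[Si](C)(C)O[C@@H]1[C@@H](O[Si](C)(C)C(C)(C)C)CC(C)=C[C@@H](CC(=O)OC)C1(C)C | intermediate
16 | fructone, ethyl 2-(2-methyl-1,3-dioxolan-2-yl)acetate | CCOC(=O)CC1(C)OCCO1 | starting material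
17 | 2-(2-methyl-1,3-dioxolan-2-yl)acetaldehyde | O=CCC1(C)OCCO1 | intermediate
18 | β-hydroxy ester (aldol of 15 and 17; mixture at C11 and C1) | CC(C)(C)[Si](C)(C)O[C@@H]1[C@@H](O[Si](C)(C)C(C)(C)C)CC(C)=C[C@@H](C(C(=O)OC)C(O)CC2(C)OCCO2)C1(C)C | intermediate
19 | β-keto ester (C11 epimers), precursor of the key step | CC(C)(C)[Si](C)(C)O[C@@H]1[C@@H](O[Si](C)(C)C(C)(C)C)CC(C)=C[C@@H](C(C(=O)OC)C(=O)CC2(C)OCCO2)C1(C)C | intermediate
20 | O-TBS enol ether of 19 (C11=C1, reactive geometry with C5 cis to C2) | CC(C)(C)[Si](C)(C)O[C@@H]1[C@@H](O[Si](C)(C)C(C)(C)C)CC(C)=C[C@@H](/C(C(=O)OC)=C(/O[Si](C)(C)C(C)(C)C)CC2(C)OCCO2)C1(C)C | intermediate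
21 | tricyclic β-keto ester: longipinan-1-one with C11–CO2Me, C3(CH3)(OCH2CH2OTBS) (C3 mixture), 7,8-bis-OTBS | CC(C)(C)[Si](C)(C)O[C@@H]1[C@@H](O[Si](C)(C)C(C)(C)C)C[C@@]2(C)[C@]3(C(=O)OC)C(=O)CC(C)(OCCO[Si](C)(C)C(C)(C)C)[C@H]2[C@@H]3C1(C)C | intermediate
22 | tricyclic enone ester: longipin-2-en-1-one with C11–CO2Me, 7,8-bis-OTBS | CC(C)(C)[Si](C)(C)O[C@@H]1[C@@H](O[Si](C)(C)C(C)(C)C)C[C@@]2(C)[C@]3(C(=O)OC)C(=O)C=C(C)[C@H]2[C@@H]3C1(C)C | intermediate
23 | bridgehead β-keto acid (C11–CO2H) | CC(C)(C)[Si](C)(C)O[C@@H]1[C@@H](O[Si](C)(C)C(C)(C)C)C[C@@]2(C)[C@]3(C(=O)O)C(=O)C=C(C)[C@H]2[C@@H]3C1(C)C | intermediate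
24 | 7,8-bis-OTBS longipin-2-en-1-one | CC(C)(C)[Si](C)(C)O[C@@H]1[C@@H](O[Si](C)(C)C(C)(C)C)C[C@@]2(C)[C@@H]3C(=O)C=C(C)[C@H]2[C@@H]3C1(C)C | intermediate
25 | 7,8-dihydroxylongipin-2-en-1-one (trans-diol) | O[C@@H]1[C@@H](O)C[C@@]2(C)[C@@H]3C(=O)C=C(C)[C@H]2[C@@H]3C1(C)C | intermediate
26 | 7-hydroxy-8-isobutyryloxylongipin-2-en-1-one | O[C@@H]1[C@@H](OC(=O)C(C)C)C[C@@]2(C)[C@@H]3C(=O)C=C(C)[C@H]2[C@@H]3C1(C)C | intermediate
27 | 7-angeloyloxy-8-isobutyryloxylongipin-2-en-1-one | C/C=C(/C)C(=O)O[C@@H]1[C@@H](OC(=O)C(C)C)C[C@@]2(C)[C@@H]3C(=O)C=C(C)[C@H]2[C@@H]3C1(C)C | target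

**Step count**

Total steps: 19. Longest linear sequence: 18 (steps 1 to 9 and 11 to 19).

**Steps most likely to fail**

Step 13 (Proposed new method). The C10 cation may lose a proton or be trapped by the C7 silyl-ether oxygen before the strained four-ring closure, or the enol silane may add directly to the oxocarbenium ion.

Step 4. Face selectivity of the dioxirane may be insufficient, the C4=C10 alkene may be epoxidised as well, or the α-hydroxy ketone may racemise by enolisation in the basic buffer. The fallback sets out from 5 and returns at 7. Rubottom oxidation (mCPBA, then AcOH/H2O) should give the racemic hydroxy ketone F1. Kinetic resolution by a lipase (Candida antarctica lipase B, vinyl acetate) should acetylate one enantiomer, assumed to be (R), to the acetate F2 and leave (S)-7, which is separated.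

Step 9. Acid-catalysed dehydration of the tertiary allylic alcohol to dienes may outrun ketene acetal formation, or the [3,3] shift may stall at the neopentyl terminus C5. The fallback sets out from 13 and returns at 15. n-BuLi then ClCO2Me should give the tertiary allylic methyl carbonate F3. Tsuji–Trost allylic alkylation with NaCH(CO2Me)2 and Pd(PPh3)4 (double inversion, attack at the less substituted terminus C5) should give the malonate F4 with the same C5 configuration. Krapcho dealkoxycarbonylation (LiCl, wet DMSO, 150 °C) then gives 15.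

Further compounds
F1 | step 4 | racemic 7-hydroxy-2,2,5-trimethylcyclohept-4-en-1-one | O=C1C(O)CC(C)=CCC1(C)C
F2 | step 4 | (R)-7-acetoxy-2,2,5-trimethylcyclohept-4-en-1-one | O=C1[C@H](OC(C)=O)CC(C)=CCC1(C)C
F3 | step 9 | methyl carbonate of 13 | CC(C)(C)[Si](C)(C)O[C@@H]1[C@@H](O[Si](C)(C)C(C)(C)C)C[C@@](C)(OC(=O)OC)C=CC1(C)C
F4 | step 9 | dimethyl malonate at C5 (C4=C10 alkene) | CC(C)(C)[Si](C)(C)O[C@@H]1[C@@H](O[Si](C)(C)C(C)(C)C)CC(C)=C[C@@H](C(C(=O)OC)C(=O)OC)C1(C)C
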